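**Strategy.** The synthesis rests on disconnecting the bond between the allylic CH2 and the vinylic CH of the (E)-CH=C(CH3) alkene, next to the single stereocentre. The acyclic CH(stereocentre)–CH2 pair between the isopropenyl group and that alkene is treated as a former vinyl group: a palladium-catalysed, three-component conjunctive cross-coupling joins a 2-silyloxyethyl boronate, vinyllithium and the (E)-alkenyl bromide that carries the (Z)-enoate arm, forming both the CH2–CH= bond and the bond from the stereocentre to its ethylene arm, and setting the stereocentre by ligand control. The precursor is an achiral vinyl borate; its boron is later exchanged for isopropenyl, and the butenolide ring is attached last by Still–Gennari olefination.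

Key step: step 7

Assumption: the sense of induction of the ferrocenyl bisphosphine in step 7 is not derived here; the antipode that delivers the (9R)-boronate 14 is to be used (both antipodes are commercial; the (Sp,Sp) form is written).

**Step 1**
Reactants: 1 (2-bromoethoxy)(tert-butyl)dimethylsilane
Product: 2 tert-butyldimethyl[2-(4,4,5,5-tetramethyl-1,3,2-dioxaborolan-2-yl)ethoxy]silane
Conditions: B2pin2 (1.5 equiv), CuI (10 mol %), PPh3 (13 mol %), LiOMe (2 equiv), DMF, 25 °C
Reagents that add atoms: bis(pinacolato)diboron, CC1(C)OB(OC1(C)C)B1OC(C)(C)C(C)(C)O1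
Why: Copper-catalysed borylation of a primary alkyl bromide is established for 2-alkoxyethyl bromides and should leave the silyl ether untouched.

**Step 2**
Reactants: 3 pent-4-yn-1-ol
Product: 5 (E)-5-bromo-4-methylpent-4-en-1-ol, via alkenylalane 4 (not isolated)
Conditions: AlMe3 (3 equiv), Cp2ZrCl2 (zirconocene dichloride, 25 mol %), CH2Cl2, 0 → 25 °C; then NBS, THF, −30 → 0 °C
Reagents that add atoms: trimethylaluminium, C[Al](C)C; N-bromosuccinimide, O=C1CCC(=O)N1Br
Why: Negishi zirconium-catalysed carboalumination adds CH3 and Al syn across the terminal alkyne with Al at the terminus, and bromination of the alkenyl–Al bond with retention fixes the E geometry.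

**Step 3**
Reactants: 5 (E)-5-bromo-4-methylpent-4-en-1-ol
Product: 6 (E)-5-bromo-4-methylpent-4-enal
Conditions: Dess–Martin periodinane, CH2Cl2, 0 → 25 °C
Reagents that add atoms: none
Why: Dess–Martin oxidation stops at the aldehyde and should not touch the alkenyl bromide.

**Step 4**
Reactants: 7 diphenyl phosphite, 8 tert-butyl bromoacetate
Product: 9 tert-butyl 2-(diphenoxyphosphoryl)acetate
Conditions: Et3N, CH2Cl2, 0 → 25 °C
Reagents that add atoms: none
Why: Michaelis–Becker-type P-alkylation of the diaryl phosphite by the activated α-bromo ester under amine base gives the Ando-type phosphonate.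

**Step 5**
Reactants: 9 tert-butyl 2-(diphenoxyphosphoryl)acetate, 10 5-bromo-2-methylpent-2-ene
Product: 11 tert-butyl 2-(diphenoxyphosphoryl)-6-methylhept-5-enoate (racemic)
Conditions: NaH, DMF, 0 → 50 °C (9 in excess)
Reagents that add atoms: none
Why: SN2 C-alkylation of the stabilised phosphonoacetate anion by the primary bromide installs the 4-methylpent-3-enyl branch, with mono-alkylation favoured by the excess of 9.

**Step 6**
Reactants: 11 tert-butyl 2-(diphenoxyphosphoryl)-6-methylhept-5-enoate, 6 (E)-5-bromo-4-methylpent-4-enal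
Product: 12 tert-butyl (2Z,6E)-7-bromo-6-methyl-2-(4-methylpent-3-en-1-yl)hepta-2,6-dienoate
Conditions: NaH, THF, 0 °C; then 6, −78 → 0 °C
Reagents that add atoms: none
Why: Ando-type Horner–Wadsworth–Emmons olefination, in which the diaryl phosphonate collapses kinetically through the cis-oxaphosphetane, should place the ester cis to the aldehyde-derived chain (2Z).

**Step 7**
Reactants: 2 tert-butyldimethyl[2-(4,4,5,5-tetramethyl-1,3,2-dioxaborolan-2-yl)ethoxy]silane, 12 tert-butyl (2Z,6E)-7-bromo-6-methyl-2-(4-methylpent-3-en-1-yl)hepta-2,6-dienoate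
Product: 14 tert-butyl (2Z,6E,9R)-11-[(tert-butyldimethylsilyl)oxy]-6-methyl-2-(4-methylpent-3-en-1-yl)-9-(4,4,5,5-tetramethyl-1,3,2-dioxaborolan-2-yl)undeca-2,6-dienoate, via vinyl borate 13 (not isolated)
Conditions: vinyllithium (halide-free, from Sn(CH=CH2)4 and n-BuLi), THF, −78 → 25 °C; then 12, Pd(OAc)2 (2 mol %), (Sp,Sp)-1,1'-bis[bis(4-methoxy-3,5-dimethylphenyl)phosphino]-2,2'-bis[(R)-α-(dimethylamino)benzyl]ferrocene (MandyPhos-type ligand, 2.4 mol %), NaOTf (2 equiv), THF, 40 °C
Reagents that add atoms: vinyllithium, [Li]C=C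
Why: Vinyllithium adds to the boron of 2 to give the four-coordinate vinyl borate 13; the cationic alkenylpalladium species formed from 12 by oxidative addition (bromide removed as NaBr) binds the vinyl π-bond and triggers a 1,2-metallate shift of the 2-silyloxyethyl group from boron to the α-carbon anti to palladium, and reductive elimination from the resulting alkyl(alkenyl)palladium forms the C8–C7 bond (numbering of 14). The closest known reaction type is the palladium-catalysed enantioselective conjunctive cross-coupling of vinyl boronate ate complexes with alkenyl electrophiles, applied here to a new migrating group and bromide. No ring is closed. The new stereocentre C9 is set by the C2-symmetric ferrocenyl bisphosphine, which selects the alkene face bound by palladium while the migration is stereospecifically anti. The step needs the metallate shift to outrun direct vinyl transfer, β-hydride elimination and loss of silanolate from the β-silyloxyethyl borate; the wide-bite-angle ligand, the halide-free cationic palladium and the mild temperature should secure this, while oxidative addition and reductive elimination retain the 6E geometry and the hindered tert-butyl (Z)-enoate stays inert.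

**Step 8**
Reactants: 14 tert-butyl (2Z,6E,9R)-11-[(tert-butyldimethylsilyl)oxy]-6-methyl-2-(4-methylpent-3-en-1-yl)-9-(4,4,5,5-tetramethyl-1,3,2-dioxaborolan-2-yl)undeca-2,6-dienoate
Product: 17 tert-butyl (2Z,6E,9R)-9-{2-[(tert-butyldimethylsilyl)oxy]ethyl}-6,10-dimethyl-2-(4-methylpent-3-en-1-yl)undeca-2,6,10-trienoate, via isopropenyl borate 15 (not isolated), via iodoalkyl boronate 16 (not isolated)
Conditions: isopropenyllithium (from 2-bromopropene and t-BuLi), THF, −78 °C; then I2, MeOH/THF, −78 °C; then NaOMe, MeOH, −78 → 25 °C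
Reagents that add atoms: isopropenyllithium, [Li]C(C)=C
Why: In this Zweifel olefination the alkene of borate 15 is iodinated, the secondary alkyl group migrates from boron to carbon with retention at C9, and methoxide-induced anti elimination of boron and iodide from 16 releases the isopropenyl group, borate formation at −78 °C being expected to outpace attack on the hindered tert-butyl enoate.

**Step 9**
Reactants: 17 tert-butyl (2Z,6E,9R)-9-{2-[(tert-butyldimethylsilyl)oxy]ethyl}-6,10-dimethyl-2-(4-methylpent-3-en-1-yl)undeca-2,6,10-trienoate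
Product: 18 tert-butyl (2Z,6E,9R)-9-(2-hydroxyethyl)-6,10-dimethyl-2-(4-methylpent-3-en-1-yl)undeca-2,6,10-trienoate
Conditions: TBAF, THF, 0 → 25 °C
Reagents that add atoms: none
Why: Fluoride desilylation frees the primary alcohol without affecting the tert-butyl ester or the alkenes.

**Step 10**
Reactants: 18 tert-butyl (2Z,6E,9R)-9-(2-hydroxyethyl)-6,10-dimethyl-2-(4-methylpent-3-en-1-yl)undeca-2,6,10-trienoate
Product: 19 tert-butyl (2Z,6E,9R)-9-(2-iodoethyl)-6,10-dimethyl-2-(4-methylpent-3-en-1-yl)undeca-2,6,10-trienoate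
Conditions: I2, PPh3, imidazole, CH2Cl2, 0 → 25 °C
Reagents that add atoms: iodine, II
Why: Appel iodination converts the primary alcohol to the iodide under neutral conditions that leave C9 and the alkenes alone.

**Step 11**
Reactants: 19 tert-butyl (2Z,6E,9R)-9-(2-iodoethyl)-6,10-dimethyl-2-(4-methylpent-3-en-1-yl)undeca-2,6,10-trienoate, 20 methyl 2-[bis(2,2,2-trifluoroethoxy)phosphoryl]acetate
Product: 21 tert-butyl (2Z,6E,9S)-9-{3-[bis(2,2,2-trifluoroethoxy)phosphoryl]-4-methoxy-4-oxobutyl}-6,10-dimethyl-2-(4-methylpent-3-en-1-yl)undeca-2,6,10-trienoate (both epimers at the phosphonate carbon)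
Conditions: 20 (2.5 equiv), NaH, DMF, 25 → 45 °C
Reagents that add atoms: none
Why: SN2 alkylation of the Still–Gennari phosphonoacetate anion by the primary iodide builds the α-substituted phosphonate, the soft weakly basic anion sparing the enoate.

**Step 12**
Reactants: 21 tert-butyl (2Z,6E,9S)-9-{3-[bis(2,2,2-trifluoroethoxy)phosphoryl]-4-methoxy-4-oxobutyl}-6,10-dimethyl-2-(4-methylpent-3-en-1-yl)undeca-2,6,10-trienoate
Product: 22 (2Z,6E,9S)-9-{3-[bis(2,2,2-trifluoroethoxy)phosphoryl]-4-methoxy-4-oxobutyl}-6,10-dimethyl-2-(4-methylpent-3-en-1-yl)undeca-2,6,10-trienoic acid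
Conditions: TMSOTf, 2,6-lutidine, CH2Cl2, 0 → 25 °C; then H2O (pH 4 buffer)
Reagents that add atoms: none
Why: Silyl-triflate-mediated cleavage of the tert-butyl ester (loss of isobutene, then hydrolysis of the silyl ester) is aprotic and buffered, so the alkenes, the methyl ester and the phosphonate should survive.

**Step 13**
Reactants: 23 4-bromofuran-2(5H)-one, 24 [2-(1,3-dioxolan-2-yl)ethyl]zinc bromide
Product: 25 4-[2-(1,3-dioxolan-2-yl)ethyl]furan-2(5H)-one
Conditions: Pd(PPh3)4 (5 mol %), THF, 25 → 50 °C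
Reagents that add atoms: none
Why: Negishi coupling of the alkylzinc reagent with the vinylogous acyl bromide (ready oxidative addition of zerovalent palladium) places the side chain at C4 of the butenolide.

**Step 14**
Reactants: 25 4-[2-(1,3-dioxolan-2-yl)ethyl]furan-2(5H)-one
Product: 26 3-(5-oxo-2,5-dihydrofuran-3-yl)propanal
Conditions: 1 M aq. HCl, THF, 25 °C
Reagents that add atoms: water, O
Why: Acid hydrolysis of the dioxolane frees the aldehyde, the butenolide being stable to dilute aqueous acid.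

**Step 15**
Reactants: 22 (2Z,6E,9S)-9-{3-[bis(2,2,2-trifluoroethoxy)phosphoryl]-4-methoxy-4-oxobutyl}-6,10-dimethyl-2-(4-methylpent-3-en-1-yl)undeca-2,6,10-trienoic acid, 26 3-(5-oxo-2,5-dihydrofuran-3-yl)propanal
Product: 27 (2Z,6E,9S,12Z)-12-(methoxycarbonyl)-6-methyl-2-(4-methylpent-3-en-1-yl)-15-(5-oxo-2,5-dihydrofuran-3-yl)-9-(prop-1-en-2-yl)pentadeca-2,6,12-trienoic acid (CNP0162600.1)
Conditions: KN(SiMe3)2 (2.05 equiv), 18-crown-6, THF, −78 °C; then 26, −78 °C; dilute aq. HCl (pH 3) work-up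
Reagents that add atoms: none
Why: Still–Gennari olefination of the carboxylate–phosphonate dianion, with fast irreversible collapse of the trifluoroethyl phosphonate adduct, should give the 12Z enoate with the methyl ester cis to the butenolide-bearing chain, the weakly basic phosphonate anion not being expected to deprotonate the butenolide.

**Compound list**
1 | (2-bromoethoxy)(tert-butyl)dimethylsilane | CC(C)(C)[Si](C)(C)OCCBr | starting material
2 | tert-butyldimethyl[2-(4,4,5,5-tetramethyl-1,3,2-dioxaborolan-2-yl)ethoxy]silane | CC(C)(C)[Si](C)(C)OCCB1OC(C)(C)C(C)(C)O1 | intermediate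
3 | pent-4-yn-1-ol | C#CCCCO | starting material
4 | dimethyl{(1E)-5-[(dimethylalumanyl)oxy]-2-methylpent-1-en-1-yl}alumane (alkenylalane, formed in the flask) | C[Al](C)/C=C(\C)CCCO[Al](C)C | intermediate
5 | (E)-5-bromo-4-methylpent-4-en-1-ol | Br/C=C(\C)CCCO | intermediate
6 | (E)-5-bromo-4-methylpent-4-enal | Br/C=C(\C)CCC=O | intermediate
7 | diphenyl phosphite | O=[PH](Oc1ccccc1)Oc1ccccc1 | starting material
8 | tert-butyl bromoacetate | CC(C)(C)OC(=O)CBr | starting material
9 | tert-butyl 2-(diphenoxyphosphoryl)acetate | CC(C)(C)OC(=O)CP(=O)(Oc1ccccc1)Oc1ccccc1 | intermediate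
10 | 5-bromo-2-methylpent-2-ene | CC(C)=CCCBr | starting material
11 | tert-butyl 2-(diphenoxyphosphoryl)-6-methylhept-5-enoate (racemic) | CC(C)=CCCC(C(=O)OC(C)(C)C)P(=O)(Oc1ccccc1)Oc1ccccc1 | intermediate
12 | tert-butyl (2Z,6E)-7-bromo-6-methyl-2-(4-methylpent-3-en-1-yl)hepta-2,6-dienoate | Br/C=C(\C)CC/C=C(/CCC=C(C)C)C(=O)OC(C)(C)C | intermediate
13 | lithium vinyl borate of 2 (formed in the flask) | [Li+].C=C[B-]1(CCO[Si](C)(C)C(C)(C)C)OC(C)(C)C(C)(C)O1 | intermediate
14 | tert-butyl (2Z,6E,9R)-11-[(tert-butyldimethylsilyl)oxy]-6-methyl-2-(4-methylpent-3-en-1-yl)-9-(4,4,5,5-tetramethyl-1,3,2-dioxaborolan-2-yl)undeca-2,6-dienoate | CC(C)(C)[Si](C)(C)OCC[C@H](B1OC(C)(C)C(C)(C)O1)C/C=C(\C)CC/C=C(/CCC=C(C)C)C(=O)OC(C)(C)C | intermediate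
15 | lithium isopropenyl borate of 14 (formed in the flask) | [Li+].CC(C)(C)[Si](C)(C)OCC[C@H]([B-]1(C(C)=C)OC(C)(C)C(C)(C)O1)C/C=C(\C)CC/C=C(/CCC=C(C)C)C(=O)OC(C)(C)C | intermediate
16 | β-iodoalkyl boronate after 1,2-migration (formed in the flask; configuration at the boron-bearing carbon not relevant) | CC(C)(C)[Si](C)(C)OCC[C@H](C(C)(CI)B1OC(C)(C)C(C)(C)O1)C/C=C(\C)CC/C=C(/CCC=C(C)C)C(=O)OC(C)(C)C | intermediate
17 | tert-butyl (2Z,6E,9R)-9-{2-[(tert-butyldimethylsilyl)oxy]ethyl}-6,10-dimethyl-2-(4-methylpent-3-en-1-yl)undeca-2,6,10-trienoate | CC(C)(C)[Si](C)(C)OCC[C@H](C(C)=C)C/C=C(\C)CC/C=C(/CCC=C(C)C)C(=O)OC(C)(C)C | intermediate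
18 | tert-butyl (2Z,6E,9R)-9-(2-hydroxyethyl)-6,10-dimethyl-2-(4-methylpent-3-en-1-yl)undeca-2,6,10-trienoate | OCC[C@H](C(C)=C)C/C=C(\C)CC/C=C(/CCC=C(C)C)C(=O)OC(C)(C)C | intermediate
19 | tert-butyl (2Z,6E,9R)-9-(2-iodoethyl)-6,10-dimethyl-2-(4-methylpent-3-en-1-yl)undeca-2,6,10-trienoate | ICC[C@H](C(C)=C)C/C=C(\C)CC/C=C(/CCC=C(C)C)C(=O)OC(C)(C)C | intermediate
20 | methyl 2-[bis(2,2,2-trifluoroethoxy)phosphoryl]acetate | COC(=O)CP(=O)(OCC(F)(F)F)OCC(F)(F)F | starting material
21 | tert-butyl (2Z,6E,9S)-9-{3-[bis(2,2,2-trifluoroethoxy)phosphoryl]-4-methoxy-4-oxobutyl}-6,10-dimethyl-2-(4-methylpent-3-en-1-yl)undeca-2,6,10-trienoate (both epimers at the phosphonate carbon) | COC(=O)C(CC[C@H](C(C)=C)C/C=C(\C)CC/C=C(/CCC=C(C)C)C(=O)OC(C)(C)C)P(=O)(OCC(F)(F)F)OCC(F)(F)F | intermediate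
22 | (2Z,6E,9S)-9-{3-[bis(2,2,2-trifluoroethoxy)phosphoryl]-4-methoxy-4-oxobutyl}-6,10-dimethyl-2-(4-methylpent-3-en-1-yl)undeca-2,6,10-trienoic acid | COC(=O)C(CC[C@H](C(C)=C)C/C=C(\C)CC/C=C(/CCC=C(C)C)C(=O)O)P(=O)(OCC(F)(F)F)OCC(F)(F)F | intermediate
23 | 4-bromofuran-2(5H)-one | O=C1OCC(Br)=C1 | starting material
24 | [2-(1,3-dioxolan-2-yl)ethyl]zinc bromide (THF solution) | Br[Zn]CCC1OCCO1 | starting material
25 | 4-[2-(1,3-dioxolan-2-yl)ethyl]furan-2(5H)-one | O=C1OCC(CCC2OCCO2)=C1 | intermediate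
26 | 3-(5-oxo-2,5-dihydrofuran-3-yl)propanal | O=CCCC1=CC(=O)OC1 | intermediate
27 | (2Z,6E,9S,12Z)-12-(methoxycarbonyl)-6-methyl-2-(4-methylpent-3-en-1-yl)-15-(5-oxo-2,5-dihydrofuran-3-yl)-9-(prop-1-en-2-yl)pentadeca-2,6,12-trienoic acid (CNP0162600.1) | C=C(C)[C@H](C/C=C(\C)CC/C=C(/CCC=C(C)C)C(=O)O)CC/C(=C/CCC1=CC(=O)OC1)C(=O)OC | target

**Step count.** Total: 15 steps. Longest linear sequence: 10 steps (steps 2, 3, 6, 7, 8, 9, 10, 11, 12, 15; the path through steps 4 and 5 is equally long).

**Steps most likely to fail**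

1. Step 7. The β-silyloxyethyl borate 13 may lose silanolate by β-elimination before it migrates, vinyl may transfer directly to palladium, or the face selection at C9 may be poor. The fallback sets out from 12 and comes back at 17, so it also bypasses step 8. Commercial (R)-4-benzyl-1,3-oxazolidin-2-one is N-acylated with 3-methylbut-2-enoyl chloride to give (R)-4-benzyl-3-(3-methylbut-2-enoyl)-1,3-oxazolidin-2-one F1. Its sodium dienolate (NaN(SiMe3)2, THF, −78 °C) is alkylated at the α-carbon, anti to the benzyl group, with commercial tert-butyl(2-iodoethoxy)dimethylsilane to give the deconjugated α-isopropenyl imide (R)-4-benzyl-3-[(2R)-4-[(tert-butyldimethylsilyl)oxy]-2-(prop-1-en-2-yl)butanoyl]-1,3-oxazolidin-2-one F2. Reduction with LiBH4 gives (2R)-4-[(tert-butyldimethylsilyl)oxy]-2-(prop-1-en-2-yl)butan-1-ol F3, and I2/PPh3/imidazole gives tert-butyl{[(3R)-3-(iodomethyl)-4-methylpent-4-en-1-yl]oxy}dimethylsilane F4. Zinc insertion (Zn dust, LiCl, THF) gives {(2R)-4-[(tert-butyldimethylsilyl)oxy]-2-(prop-1-en-2-yl)butyl}zinc iodide F5. Negishi coupling of F5 with bromide 12 (Pd(dppf)Cl2, THF/DMA, 50 °C) forms the same CH2–CH= bond and gives 17.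

2. Step 8. The alkenyllithium may attack or γ-deprotonate the enoate, borate formation at the hindered secondary boron may be incomplete, or iodine may react at other alkenes. The fallback sets out from 6 and comes back at 17; it runs the boron chemistry before any ester is present. Aldehyde 6 is converted with HC(OMe)3/MeOH/pyridinium tosylate into (E)-1-bromo-5,5-dimethoxy-2-methylpent-1-ene F6. Conjunctive coupling of F6 with borate 13 under the conditions of step 7 gives tert-butyl{[(3R,5E)-9,9-dimethoxy-6-methyl-3-(4,4,5,5-tetramethyl-1,3,2-dioxaborolan-2-yl)non-5-en-1-yl]oxy}dimethylsilane F7. Zweifel olefination with isopropenyllithium, I2 and NaOMe gives tert-butyl{[(3R,5E)-9,9-dimethoxy-6-methyl-3-(prop-1-en-2-yl)non-5-en-1-yl]oxy}dimethylsilane F8. Mild acetal hydrolysis (pyridinium tosylate, acetone/H2O, 25 °C) gives (4E,7R)-9-[(tert-butyldimethylsilyl)oxy]-4-methyl-7-(prop-1-en-2-yl)non-4-enal F9. Ando-type olefination of F9 with phosphonate 11 (NaH, THF, −78 → 0 °C) gives 17.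

3. Step 15. The carboxylate-bearing phosphonate dianion may react sluggishly, the butenolide aldehyde may enolise and self-condense, or Z selectivity may erode with isomers that are hard to separate at the acid stage. The fallback sets out from 21 and comes back at 27; it reverses the order of olefination and ester cleavage. Still–Gennari olefination of the tert-butyl ester 21 with 26 (KN(SiMe3)2, one equivalent, 18-crown-6, THF, −78 °C) gives tert-butyl (2Z,6E,9S,12Z)-12-(methoxycarbonyl)-6-methyl-2-(4-methylpent-3-en-1-yl)-15-(5-oxo-2,5-dihydrofuran-3-yl)-9-(prop-1-en-2-yl)pentadeca-2,6,12-trienoate F10, which is purified as the neutral diester. Lewis-acid cleavage of the tert-butyl ester (ZnBr2, CH2Cl2, 25 °C) then gives 27.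

**Further compounds**
F1 | step 7 | (R)-4-benzyl-3-(3-methylbut-2-enoyl)-1,3-oxazolidin-2-one | CC(C)=CC(=O)N1[C@H](Cc2ccccc2)COC1=O
F2 | step 7 | (R)-4-benzyl-3-[(2R)-4-[(tert-butyldimethylsilyl)oxy]-2-(prop-1-en-2-yl)butanoyl]-1,3-oxazolidin-2-one | CC(C)(C)[Si](C)(C)OCC[C@H](C(C)=C)C(=O)N1[C@H](Cc2ccccc2)COC1=O
F3 | step 7 | (2R)-4-[(tert-butyldimethylsilyl)oxy]-2-(prop-1-en-2-yl)butan-1-ol | CC(C)(C)[Si](C)(C)OCC[C@H](C(C)=C)CO
F4 | step 7 | tert-butyl{[(3R)-3-(iodomethyl)-4-methylpent-4-en-1-yl]oxy}dimethylsilane | CC(C)(C)[Si](C)(C)OCC[C@H](C(C)=C)CI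
F5 | step 7 | {(2R)-4-[(tert-butyldimethylsilyl)oxy]-2-(prop-1-en-2-yl)butyl}zinc iodide | CC(C)(C)[Si](C)(C)OCC[C@H](C(C)=C)C[Zn]I
F6 | step 8 | (E)-1-bromo-5,5-dimethoxy-2-methylpent-1-ene | Br/C=C(\C)CCC(OC)OC
F7 | step 8 | tert-butyl{[(3R,5E)-9,9-dimethoxy-6-methyl-3-(4,4,5,5-tetramethyl-1,3,2-dioxaborolan-2-yl)non-5-en-1-yl]oxy}dimethylsilane | CC(C)(C)[Si](C)(C)OCC[C@H](B1OC(C)(C)C(C)(C)O1)C/C=C(\C)CCC(OC)OC
F8 | step 8 | tert-butyl{[(3R,5E)-9,9-dimethoxy-6-methyl-3-(prop-1-en-2-yl)non-5-en-1-yl]oxy}dimethylsilane | CC(C)(C)[Si](C)(C)OCC[C@H](C(C)=C)C/C=C(\C)CCC(OC)OC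
F9 | step 8 | (4E,7R)-9-[(tert-butyldimethylsilyl)oxy]-4-methyl-7-(prop-1-en-2-yl)non-4-enal | CC(C)(C)[Si](C)(C)OCC[C@H](C(C)=C)C/C=C(\C)CCC=O
F10 | step 15 | tert-butyl (2Z,6E,9S,12Z)-12-(methoxycarbonyl)-6-methyl-2-(4-methylpent-3-en-1-yl)-15-(5-oxo-2,5-dihydrofuran-3-yl)-9-(prop-1-en-2-yl)pentadeca-2,6,12-trienoate | C=C(C)[C@H](C/C=C(\C)CC/C=C(/CCC=C(C)C)C(=O)OC(C)(C)C)CC/C(=C/CCC1=CC(=O)OC1)C(=O)OC
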